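The route rests on disconnecting the C1–C2 bond of the 3,7-dioxabicyclo[3.3.0]octan-8-one core, between the lactone α-carbon C1 and the aryl-bearing carbon C2 of the tetrahydrofuran ring. Because C2 is flanked by ring oxygen O3 and an electron-rich arene while C1 is enolisable next to the lactone carbonyl C8, an intramolecular Mukaiyama aldol-type addition of the lactone silyl ketene acetal to a tethered oxocarbenium ion closes the tetrahydrofuran ring and sets C1 and C2 in one operation, giving the cis-fused exo,exo bicycle. Its precursor is an Evans-aldol-derived trans-4-(hydroxymethyl)-5-aryl-γ-butyrolactone whose alcohol carries the second aryl aldehyde as a mixed methyl acetal; benzyl ethers mask all five phenols.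

Key step: step 7

Remark: locants C1–C8 refer to the 3,7-dioxabicyclo[3.3.0]octan-8-one core (C1 and C5 ring fusion, C2 aryl-bearing carbon of the tetrahydrofuran ring, O3, C4, C6 aryl-bearing carbon of the lactone ring, O7, C8 carbonyl).
Remark: 11, 12 and 13 are taken as mixtures of epimers at the acetal carbon, which becomes planar in step 7; aldehydes 4 and 9 are taken as commercial.

Step 1
Reactants: 1 (S)-4-benzyl-1,3-oxazolidin-2-one; 2 methyl 4-chloro-4-oxobutanoate
Product: 3 methyl 4-[(4S)-4-benzyl-2-oxo-1,3-oxazolidin-3-yl]-4-oxobutanoate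
Conditions: n-BuLi, THF, −78 °C; then 2, −78 → 0 °C
Reagents that add atoms: none
Why: N-acylation of the lithiated oxazolidinone by the acid chloride is the standard entry to Evans imides, and the methyl ester is untouched at low temperature.

Step 2
Reactants: 3 methyl 4-[(4S)-4-benzyl-2-oxo-1,3-oxazolidin-3-yl]-4-oxobutanoate; 4 3,4,5-tris(benzyloxy)benzaldehyde
Product: 6 (4S)-4-benzyl-3-{(2S,3S)-5-oxo-2-[3,4,5-tris(benzyloxy)phenyl]oxolane-3-carbonyl}-1,3-oxazolidin-2-one (trans lactone imide), via syn-aldol adduct 5 (not isolated)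
Conditions: Bu2BOTf, iPr2NEt, CH2Cl2, −78 → 0 °C; 4, −78 → 0 °C; pH 7 buffer, MeOH, 30% H2O2, 0 °C; then PPTS (cat.), toluene, 60 °C
Reagents that add atoms: none
Why: Evans syn-aldol reaction, in which the (Z)-boron enolate formed next to the imide carbonyl adds to the aldehyde through a chair Zimmerman–Traxler transition state on the face remote from the benzyl group of the (S)-auxiliary, which sets both new centres as (3S,4S), and the syn adduct then lactonises onto the methyl ester to the trans-4,5-disubstituted γ-lactone, the configuration later found at C5 and C6.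

Step 3
Reactants: 6 (4S)-4-benzyl-3-{(2S,3S)-5-oxo-2-[3,4,5-tris(benzyloxy)phenyl]oxolane-3-carbonyl}-1,3-oxazolidin-2-one
Product: 7 (2S,3S)-5-oxo-2-[3,4,5-tris(benzyloxy)phenyl]oxolane-3-carboxylic acid
Conditions: LiOH, H2O2, THF/H2O, 0 °C; Na2SO3; HCl to pH 2
Reagents that add atoms: hydrogen peroxide, OO
Why: Hydroperoxide cleavage of an Evans imide, in which LiOOH attacks the exocyclic carbonyl selectively, sulfite reduces the peracid and acidification closes again any lactone opened by hydroxide, so that neither stereocentre is touched and the auxiliary is recovered.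

Step 4
Reactants: 7 (2S,3S)-5-oxo-2-[3,4,5-tris(benzyloxy)phenyl]oxolane-3-carboxylic acid
Product: 8 (4R,5S)-4-(hydroxymethyl)-5-[3,4,5-tris(benzyloxy)phenyl]oxolan-2-one
Conditions: BH3·SMe2, THF, 0 °C → rt; MeOH quench
Reagents that add atoms: none
Why: Chemoselective borane reduction of a carboxylic acid through its acyloxyborane in the presence of the lactone and the benzyl ethers, under non-basic conditions that avoid alkoxide-driven translactonisation to the isomeric γ-lactone.

Step 5
Reactants: 9 3,4-bis(benzyloxy)benzaldehyde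
Product: 10 1,2-bis(benzyloxy)-4-(dimethoxymethyl)benzene
Conditions: HC(OMe)3, TsOH·H2O (cat.), MeOH, rt; Et3N quench
Reagents that add atoms: trimethyl orthoformate, COC(OC)OC
Why: Acid-catalysed acetalisation of an aryl aldehyde, driven to completion by the orthoformate, which consumes the water and ends as methyl formate.

Step 6
Reactants: 8 (4R,5S)-4-(hydroxymethyl)-5-[3,4,5-tris(benzyloxy)phenyl]oxolan-2-one; 10 1,2-bis(benzyloxy)-4-(dimethoxymethyl)benzene
Product: 12 (4R,5S)-4-({[3,4-bis(benzyloxy)phenyl](methoxy)methoxy}methyl)-5-[3,4,5-tris(benzyloxy)phenyl]oxolan-2-one (mixed acetal), via α-chloro ether 11 (not isolated)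
Conditions: 10, AcCl, CH2Cl2, 0 °C → rt, evaporate; then 8, iPr2NEt, CH2Cl2, −20 → 0 °C
Reagents that add atoms: none
Why: Acetyl chloride converts the dimethyl acetal into the α-chloro ether, which alkylates the primary alcohol through its oxocarbenium ion pair in the presence of iPr2NEt just as in a methoxymethyl ether formation (SN1-type O-alkylation), without forming an alkoxide that could move the lactone; the new acetal centre is formed as both epimers and is erased in step 7.

Step 7
Reactants: 12 (4R,5S)-4-({[3,4-bis(benzyloxy)phenyl](methoxy)methoxy}methyl)-5-[3,4,5-tris(benzyloxy)phenyl]oxolan-2-one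
Product: 14 (1S,2S,5R,6S)-2-[3,4-bis(benzyloxy)phenyl]-6-[3,4,5-tris(benzyloxy)phenyl]-3,7-dioxabicyclo[3.3.0]octan-8-one, via trimethylsilyl ketene acetal 13 (not isolated)
Conditions: LDA (LiN(iPr)2), TMSCl, THF, −78 °C; evaporate, CH2Cl2 (0.01 M); TMSOTf (0.1 equiv), −78 → −40 °C; aq. NaHCO3
Reagents that add atoms: none
Why: LDA with TMSCl present converts the lactone into the O-silyl ketene acetal 13; catalytic TMSOTf then silylates the more basic and less hindered methoxy oxygen of the mixed acetal, MeOSiMe3 leaves, and the (E)-oxocarbenium ion at C2, stabilised by O3 and by the para-benzyloxy group, is captured by C1 of the ketene acetal, whose silyl group is handed on so that the silyl triflate turns over. The closest known reaction types are the Mukaiyama aldol-type addition of silyl ketene acetals to acetals in its intramolecular form and the Lewis-acid rearrangement of 4,5-dihydro-1,3-dioxepins to 2-substituted tetrahydrofuran-3-carbaldehydes, which runs through the same tethered enolate and oxocarbenium pair. The tetrahydrofuran ring closes in a 5-(enolexo)-endo-trig mode, with the C2=O3 bond of the oxocarbenium ion inside the new ring. C1 is controlled by the stereocentre C5: its CH2–O arm can deliver C2 only to the face of the ketene acetal on which it stands, which enforces the cis ring fusion. C2 is controlled by the (E)-geometry of the oxocarbenium ion and by an open transition state in which the aryl group lies beside H1 and away from the fully substituted C8 with its OSiMe3 group, so that the aryl group should end on the convex face (exo, 2S). The step needs ionisation at the methoxy oxygen and not at the tether oxygen, and ring closure faster than intermolecular addition; the basicity difference of the two acetal oxygens, the five-membered transition state and high dilution at −78 °C should secure this.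

Step 8
Reactants: 14 (1S,2S,5R,6S)-2-[3,4-bis(benzyloxy)phenyl]-6-[3,4,5-tris(benzyloxy)phenyl]-3,7-dioxabicyclo[3.3.0]octan-8-one
Product: 15 (1S,2S,5R,6S)-2-(3,4-dihydroxyphenyl)-6-(3,4,5-trihydroxyphenyl)-3,7-dioxabicyclo[3.3.0]octan-8-one (target)
Conditions: H2 (1 atm), 10% Pd/C, EtOAc/MeOH, rt; work-up under argon
Reagents that add atoms: none
Why: Catalytic hydrogenolysis of the five aryl benzyl ethers, which should be cleaved much faster than the benzylic C–O bonds of the lactone and the cyclic ether under neutral conditions, the reaction being stopped after uptake of five equivalents of hydrogen with no stereocentre affected.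

Compound list
1 | (S)-4-benzyl-1,3-oxazolidin-2-one | O=C1OC[C@H](Cc2ccccc2)N1 | starting material
2 | methyl 4-chloro-4-oxobutanoate | COC(=O)CCC(=O)Cl | starting material
3 | methyl 4-[(4S)-4-benzyl-2-oxo-1,3-oxazolidin-3-yl]-4-oxobutanoate | COC(=O)CCC(=O)N1[C@@H](Cc2ccccc2)COC1=O | intermediate
4 | 3,4,5-tris(benzyloxy)benzaldehyde | O=Cc1cc(OCc2ccccc2)c(OCc2ccccc2)c(OCc2ccccc2)c1 | starting material
5 | methyl (3S,4S)-3-{[(4S)-4-benzyl-2-oxo-1,3-oxazolidin-3-yl]carbonyl}-4-hydroxy-4-[3,4,5-tris(benzyloxy)phenyl]butanoate (syn-aldol adduct) | O[C@H](c1cc(OCc2ccccc2)c(OCc2ccccc2)c(OCc2ccccc2)c1)[C@@H](C(=O)N1[C@@H](Cc2ccccc2)COC1=O)CC(=O)OC | intermediate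
6 | (4S)-4-benzyl-3-{(2S,3S)-5-oxo-2-[3,4,5-tris(benzyloxy)phenyl]oxolane-3-carbonyl}-1,3-oxazolidin-2-one (trans) | O=C1O[C@H](c2cc(OCc3ccccc3)c(OCc3ccccc3)c(OCc3ccccc3)c2)[C@@H](C(=O)N2[C@@H](Cc3ccccc3)COC2=O)C1 | intermediate
7 | (2S,3S)-5-oxo-2-[3,4,5-tris(benzyloxy)phenyl]oxolane-3-carboxylic acid | O=C1O[C@H](c2cc(OCc3ccccc3)c(OCc3ccccc3)c(OCc3ccccc3)c2)[C@@H](C(=O)O)C1 | intermediate
8 | (4R,5S)-4-(hydroxymethyl)-5-[3,4,5-tris(benzyloxy)phenyl]oxolan-2-one | O=C1O[C@H](c2cc(OCc3ccccc3)c(OCc3ccccc3)c(OCc3ccccc3)c2)[C@@H](CO)C1 | intermediate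
9 | 3,4-bis(benzyloxy)benzaldehyde | O=Cc1ccc(OCc2ccccc2)c(OCc2ccccc2)c1 | starting material
10 | 1,2-bis(benzyloxy)-4-(dimethoxymethyl)benzene | COC(OC)c1ccc(OCc2ccccc2)c(OCc2ccccc2)c1 | intermediate
11 | 1,2-bis(benzyloxy)-4-[chloro(methoxy)methyl]benzene (racemic α-chloro ether) | COC(Cl)c1ccc(OCc2ccccc2)c(OCc2ccccc2)c1 | intermediate
12 | (4R,5S)-4-({[3,4-bis(benzyloxy)phenyl](methoxy)methoxy}methyl)-5-[3,4,5-tris(benzyloxy)phenyl]oxolan-2-one (both epimers at the acetal carbon) | O=C1O[C@H](c2cc(OCc3ccccc3)c(OCc3ccccc3)c(OCc3ccccc3)c2)[C@@H](COC(OC)c2ccc(OCc3ccccc3)c(OCc3ccccc3)c2)C1 | intermediate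
13 | {[(2S,3R)-3-({[3,4-bis(benzyloxy)phenyl](methoxy)methoxy}methyl)-2-[3,4,5-tris(benzyloxy)phenyl]-2,3-dihydrofuran-5-yl]oxy}trimethylsilane (silyl ketene acetal) | C[Si](C)(C)OC1=C[C@H](COC(OC)c2ccc(OCc3ccccc3)c(OCc3ccccc3)c2)[C@@H](c2cc(OCc3ccccc3)c(OCc3ccccc3)c(OCc3ccccc3)c2)O1 | intermediate
14 | (1S,2S,5R,6S)-2-[3,4-bis(benzyloxy)phenyl]-6-[3,4,5-tris(benzyloxy)phenyl]-3,7-dioxabicyclo[3.3.0]octan-8-one (cis-fused, both aryl groups exo) | O=C1O[C@H](c2cc(OCc3ccccc3)c(OCc3ccccc3)c(OCc3ccccc3)c2)[C@H]2CO[C@H](c3ccc(OCc4ccccc4)c(OCc4ccccc4)c3)[C@@H]12 | intermediate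
15 | (1S,2S,5R,6S)-2-(3,4-dihydroxyphenyl)-6-(3,4,5-trihydroxyphenyl)-3,7-dioxabicyclo[3.3.0]octan-8-one | O=C1O[C@H](c2cc(O)c(O)c(O)c2)[C@H]2CO[C@H](c3ccc(O)c(O)c3)[C@@H]12 | target

Total step count: 8. Longest linear sequence: 7 steps (steps 1, 2, 3, 4, 6, 7, 8); step 5 is a one-step branch.

Steps most likely to fail

Step 7 (key ring closure). Three processes may go wrong: ionisation of the mixed acetal at the tether oxygen, with loss of the aryl aldehyde unit or intermolecular addition; protodesilylation of the ketene acetal before it cyclises; and insufficient facial selectivity at the oxocarbenium carbon, giving endo instead of exo aryl. The fallback sets out from 8 and comes back at 14, and closes the same C1–C2 bond by carbenoid C–H insertion instead. Alcohol 8 is etherified with commercial 3,4-bis(benzyloxy)benzyl chloride (AgOTf, 2,6-di-tert-butyl-4-methylpyridine, CH2Cl2) to the 3,4-bis(benzyloxy)benzyl ether F1. LiN(SiMe3)2 and 2,2,2-trifluoroethyl trifluoroacetate in THF at −78 °C give the α-trifluoroacetyl lactone F2, which is taken on without isolation with MsN3, Et3N and water in MeCN (detrifluoroacetylative diazo transfer) to the α-diazo lactone F3. Rh2(OAc)4 (catalytic) in CH2Cl2 then effects 1,5-insertion of the rhodium carbenoid into the benzylic ether C–H bond. This reaction is known on 4-(benzyloxymethyl)-5-aryl α-diazo-γ-butyrolactones and gives the cis-fused bicycle with the new aryl group endo, here the C2-endo epimer F4. Acid-mediated equilibration of the benzylic ether centre (TFA or BF3·OEt2, CH2Cl2), known for 2-aryl-3,7-dioxabicyclo[3.3.0]octanes and running through reversible C2–O3 ionisation, should then give a separable mixture of F4 and 14, with F4 recycled; the position of this equilibrium is the weak point of the fallback.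

Step 6 (mixed acetal). The very electron-rich α-chloro ether may decompose or hydrolyse before it alkylates the alcohol, and the acid-labile mixed acetal may be cleaved or scrambled during work-up and chromatography. The fallback sets out from 8 and comes back at 12, and uses silyl-ether/acetal exchange instead of alkylation. Alcohol 8 is converted (TMSCl, imidazole, CH2Cl2) into the trimethylsilyl ether F5, which is treated with an excess of dimethyl acetal 10 and catalytic TMSOTf in CH2Cl2 at −78 °C and quenched with Et3N. Kinetic transfer of one alkoxy group under these conditions should give 12, and excess 10 is recovered.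

Step 8 (debenzylation). Over-reduction may occur, that is hydrogenolysis of the benzylic C6–O7 lactone bond or of the benzylic C2–O3 ether bond once the phenols are free, and the pyrogallol ring may oxidise in air on work-up. The fallback sets out from 14 and comes back at 15, and replaces reductive cleavage by non-reductive Lewis-acid debenzylation: BCl3 with pentamethylbenzene as benzyl cation scavenger in CH2Cl2 at −78 °C, followed by a methanol quench; no new compound is formed on the way (F0).

Further compounds
F1 | step 7 | (4R,5S)-4-({[3,4-bis(benzyloxy)phenyl]methoxy}methyl)-5-[3,4,5-tris(benzyloxy)phenyl]oxolan-2-one | O=C1O[C@H](c2cc(OCc3ccccc3)c(OCc3ccccc3)c(OCc3ccccc3)c2)[C@@H](COCc2ccc(OCc3ccccc3)c(OCc3ccccc3)c2)C1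
F2 | step 7 | (4R,5S)-4-({[3,4-bis(benzyloxy)phenyl]methoxy}methyl)-3-(trifluoroacetyl)-5-[3,4,5-tris(benzyloxy)phenyl]oxolan-2-one (both epimers at C3) | O=C1O[C@H](c2cc(OCc3ccccc3)c(OCc3ccccc3)c(OCc3ccccc3)c2)[C@@H](COCc2ccc(OCc3ccccc3)c(OCc3ccccc3)c2)C1C(=O)C(F)(F)F
F3 | step 7 | (4R,5S)-4-({[3,4-bis(benzyloxy)phenyl]methoxy}methyl)-3-diazo-5-[3,4,5-tris(benzyloxy)phenyl]oxolan-2-one | O=C1O[C@H](c2cc(OCc3ccccc3)c(OCc3ccccc3)c(OCc3ccccc3)c2)[C@@H](COCc2ccc(OCc3ccccc3)c(OCc3ccccc3)c2)C1=[N+]=[N-]
F4 | step 7 | (1S,2R,5R,6S)-2-[3,4-bis(benzyloxy)phenyl]-6-[3,4,5-tris(benzyloxy)phenyl]-3,7-dioxabicyclo[3.3.0]octan-8-one (C2-endo epimer of 14) | O=C1O[C@H](c2cc(OCc3ccccc3)c(OCc3ccccc3)c(OCc3ccccc3)c2)[C@H]2CO[C@@H](c3ccc(OCc4ccccc4)c(OCc4ccccc4)c3)[C@@H]12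
F5 | step 6 | (4R,5S)-4-{[(trimethylsilyl)oxy]methyl}-5-[3,4,5-tris(benzyloxy)phenyl]oxolan-2-one | O=C1O[C@H](c2cc(OCc3ccccc3)c(OCc3ccccc3)c(OCc3ccccc3)c2)[C@@H](CO[Si](C)(C)C)C1
F0 | step 8 | none | none
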